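**Strategy.** The C50 polyene is cut at C11=C12 and C11'=C12' into a C10 dialdehyde and two identical C20 ring units, and each ring is traced back to the cyclopentene of (R)-α-campholenic aldehyde. The key step exploits the C2(H)(CH2 arm)–C1(CH3)2–C6 triad of ring A (and of its twin, ring B), which that terpene already holds with the 2R configuration. Once the arm is extended and the five-membered ring cleaved, an intramolecular aldol condensation of the 1,5-keto aldehyde forms the C4–C5 bond and closes the six-membered ring as a cyclohexenone in one operation. The precursor is an acyclic methyl ketone/aldehyde carrying the (E)-enoate arm on the stereocentre.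

Key step: step 3

Remark: carotenoid numbering is used for the ring (C1 gem-dimethyl carbon, C2 stereocentre, C3 and C4 methylenes, C5 methyl-bearing carbon, C6 chain-bearing carbon). The spatial arrangement at C2 is that of (R)-1 throughout; the R/S descriptors of compounds 4, 5 and 6 differ only because substituent priorities change.

Assumption: enantiomerically pure (R)-α-campholenic aldehyde, (2E)-3-methylpent-2-en-4-yn-1-ol and the C10 dialdehyde are taken as purchasable.

**Step 1**
Reactants: 1 (R)-α-campholenic aldehyde; 2 ethyl 2-(triphenylphosphoranylidene)propanoate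
Product: 3 ethyl (2E)-2-methyl-4-[(1R)-2,2,3-trimethylcyclopent-3-en-1-yl]but-2-enoate
Conditions: 2 (1.15 equiv), CH2Cl2, rt
Reagents that add atoms: none
Why: Wittig olefination with a stabilised α-methyl ylide should give the E-trisubstituted enoate, leaves the ring alkene and the non-enolisable stereocentre untouched, and, because it precedes ring cleavage, keeps the two future arms on C2 different.

**Step 2**
Reactants: 3 ethyl (2E)-2-methyl-4-[(1R)-2,2,3-trimethylcyclopent-3-en-1-yl]but-2-enoate
Product: 5 ethyl (2E,5S)-2,6,6-trimethyl-7-oxo-5-(2-oxoethyl)oct-2-enoate, via secondary ozonide 4 (not isolated)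
Conditions: O3 (1 equiv, Sudan Red 7B end-point), CH2Cl2, −78 °C; then PPh3, −78 °C → rt
Reagents that add atoms: ozone, [O-][O+]=O
Why: Chemoselective ozonolysis with reductive work-up should succeed because electrophilic ozone attacks the electron-rich trisubstituted ring alkene much faster than the ester-deactivated enoate, so the methyl ketone and the aldehyde are unmasked without touching the stereocentre.

**Step 3**
Reactants: 5 ethyl (2E,5S)-2,6,6-trimethyl-7-oxo-5-(2-oxoethyl)oct-2-enoate
Product: 7 ethyl (2E)-4-[(1R)-2,2-dimethyl-3-oxocyclohex-4-en-1-yl]-2-methylbut-2-enoate, via aldol adduct 6 (not isolated)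
Conditions: pyrrolidine (0.2 equiv), AcOH (0.2 equiv), toluene (0.05 M), 4 Å MS, 60 °C
Reagents that add atoms: none
Why: This is an amine-salt-catalysed intramolecular aldol condensation, the cyclodehydration half of a Robinson annulation: pyrrolidine turns the methyl ketone into its enamine (or the aldehyde into an iminium ion attacked by the ketone enol), the CH3 carbon (future C5) adds to the aldehyde carbon (C4) to give aldol 6, and loss of water gives the conjugated enone. Ring A closes in a 6-(enolendo)-exo-trig mode, with both nucleophile carbons inside the new ring and the aldehyde C=O outside it. No stereocentre is created, since the carbinol carbon of 6 becomes trigonal, and C2 keeps the configuration of 1 because it lies β to both carbonyl groups and is not enolisable. Only regioselectivity is required: the ketone can enolise solely towards its methyl group because the other α-carbon is the quaternary C1, and the reverse pairing (aldehyde α-carbon onto the ketone) would close a four-membered ring and remains a reversible dead end. Dilution should suppress intermolecular aldehyde self-condensation, and the β-substituted α-methyl enoate is too poor a Michael acceptor to compete.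

**Step 4**
Reactants: 7 ethyl (2E)-4-[(1R)-2,2-dimethyl-3-oxocyclohex-4-en-1-yl]-2-methylbut-2-enoate
Product: 9 ethyl (2E)-2-methyl-4-[(1R,4RS)-2,2,4-trimethyl-3-oxocyclohexyl]but-2-enoate, via lithium enolate 8 (not isolated)
Conditions: LiBH(s-Bu)3 (1.05 equiv), THF, −78 °C; then MeI (5 equiv), −78 → 0 °C; aq NH4Cl
Reagents that add atoms: iodomethane, CI
Why: Conjugate hydride reduction of a β-unsubstituted cyclohexenone, whose carbonyl is shielded by the adjacent C(CH3)2, gives regiodefined enolate 8, and its C-methylation installs the C5 methyl group as an epimeric mixture that is irrelevant because C5 becomes trigonal in step 5, while the less electrophilic trisubstituted enoate should survive at −78 °C.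

**Step 5**
Reactants: 9 ethyl (2E)-2-methyl-4-[(1R,4RS)-2,2,4-trimethyl-3-oxocyclohexyl]but-2-enoate
Product: 10 ethyl (2E)-2-methyl-4-[(1R)-2,2,4-trimethyl-3-{[(trifluoromethyl)sulfonyl]oxy}cyclohex-3-en-1-yl]but-2-enoate
Conditions: Tf2O (1.3 equiv), 2,6-di-tert-butyl-4-methylpyridine (1.5 equiv), CH2Cl2, 0 °C → rt
Reagents that add atoms: trifluoromethanesulfonic anhydride, O=S(=O)(OS(=O)(=O)C(F)(F)F)C(F)(F)F
Why: Enol triflate formation by O-triflylation of the ketone and loss of its only α-hydrogen can give only the C5=C6 triflate because C1 is quaternary, and the absence of a strong base avoids γ-deprotonation of the enoate.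

**Step 6**
Reactants: 11 (2E)-3-methylpent-2-en-4-yn-1-ol
Product: 12 (2E,4E)-3-methyl-5-(tributylstannyl)penta-2,4-dien-1-ol
Conditions: Bu3SnH (1.1 equiv), AIBN (5 mol %), toluene, 90 °C
Reagents that add atoms: tributyltin hydride, CCCC[SnH](CCCC)CCCC
Why: Radical hydrostannylation of a terminal alkyne places tin on the terminal carbon, and reversible stannyl-radical addition should equilibrate the vinylstannane towards the E isomer, which is separable from residual Z isomer by chromatography.

**Step 7**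
Reactants: 10 ethyl (2E)-2-methyl-4-[(1R)-2,2,4-trimethyl-3-{[(trifluoromethyl)sulfonyl]oxy}cyclohex-3-en-1-yl]but-2-enoate; 12 (2E,4E)-3-methyl-5-(tributylstannyl)penta-2,4-dien-1-ol
Product: 13 ethyl (2E)-4-{(1R)-3-[(1E,3E)-5-hydroxy-3-methylpenta-1,3-dien-1-yl]-2,2,4-trimethylcyclohex-3-en-1-yl}-2-methylbut-2-enoate
Conditions: Pd2(dba)3 (2.5 mol %), AsPh3 (20 mol %), NMP, 50 °C
Reagents that add atoms: none
Why: Stille cross-coupling of an enol triflate with an alkenylstannane under AsPh3-accelerated conditions is the established way to join hindered 2,6,6-trimethylcyclohexenyl triflates to polyene stannanes, proceeds with retention of both alkene geometries and tolerates the free hydroxyl and the ester.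

**Step 8**
Reactants: 13 ethyl (2E)-4-{(1R)-3-[(1E,3E)-5-hydroxy-3-methylpenta-1,3-dien-1-yl]-2,2,4-trimethylcyclohex-3-en-1-yl}-2-methylbut-2-enoate
Product: 14 [(2E,4E)-5-{(5R)-5-[(2E)-4-ethoxy-3-methyl-4-oxobut-2-en-1-yl]-2,6,6-trimethylcyclohex-1-en-1-yl}-3-methylpenta-2,4-dien-1-yl]triphenylphosphonium bromide
Conditions: Ph3P·HBr (1.05 equiv), EtOH, 0 °C → rt
Reagents that add atoms: triphenylphosphine hydrobromide, [Br-].c1ccc(cc1)[PH+](c1ccccc1)c1ccccc1
Why: Acid-mediated conversion of an allylic alcohol into its allylic triphenylphosphonium salt (ionisation to the delocalised trienyl cation and capture by PPh3 at the terminal carbon) is the standard entry to carotenoid Wittig salts, and ethanol as solvent cannot scramble the ethyl ester.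

**Step 9**
Reactants: 14 the C20 phosphonium bromide (2.2 equiv); 15 (2E,4E,6E)-2,7-dimethylocta-2,4,6-trienedial
Product: 18 (2R,2'R)-2,2'-bis[(2E)-4-ethoxy-3-methyl-4-oxobut-2-en-1-yl]-β,β-carotene, via C20 phosphorus ylide 16 (not isolated), via C30 aldehyde ester 17 (not isolated)
Conditions: NaOEt (2.3 equiv), EtOH/CH2Cl2, −10 °C → rt, dark; then EtOH, reflux (Z → E)
Reagents that add atoms: none
Why: Twofold Wittig olefination of the C10 dialdehyde with the semistabilised allylic ylide 16 is the classical C20 + C10 + C20 carotenoid assembly, the new C11=C12 and C11'=C12' bonds are expected as E/Z mixtures that thermal equilibration should convert into the all-E polyene, and the remote C2 and C2' centres are not affected.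

**Step 10**
Reactants: 18 (2R,2'R)-2,2'-bis[(2E)-4-ethoxy-3-methyl-4-oxobut-2-en-1-yl]-β,β-carotene
Product: 19 (2R,2'R)-2,2'-bis[(2E)-4-hydroxy-3-methylbut-2-en-1-yl]-β,β-carotene (CNP0359519.1)
Conditions: i-Bu2AlH (6 equiv), CH2Cl2/THF, −78 → −30 °C, dark; aq potassium sodium tartrate
Reagents that add atoms: none
Why: 1,2-Reduction of the two conjugated esters to primary allylic alcohols with i-Bu2AlH at low temperature should leave the polyene, the E side-chain alkenes and the C2/C2' stereocentres untouched.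

**Compound list**
1 | (R)-α-campholenic aldehyde, 2-[(1R)-2,2,3-trimethylcyclopent-3-en-1-yl]acetaldehyde | CC1=CC[C@H](CC=O)C1(C)C | starting material
2 | ethyl 2-(triphenylphosphoranylidene)propanoate | CCOC(=O)C(C)=P(c1ccccc1)(c1ccccc1)c1ccccc1 | starting material
3 | ethyl (2E)-2-methyl-4-[(1R)-2,2,3-trimethylcyclopent-3-en-1-yl]but-2-enoate | CC1=CC[C@H](C/C=C(\C)C(=O)OCC)C1(C)C | intermediate
4 | ethyl (2E)-2-methyl-4-[(3S)-1,2,2-trimethyl-6,7,8-trioxabicyclo[3.2.1]octan-3-yl]but-2-enoate (secondary ozonide, bridgehead diastereomers) | CC12OOC(O1)C[C@H](C/C=C(\C)C(=O)OCC)C2(C)C | intermediate (not isolated)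
5 | ethyl (2E,5S)-2,6,6-trimethyl-7-oxo-5-(2-oxoethyl)oct-2-enoate | CC(=O)C(C)(C)[C@H](CC=O)C/C=C(\C)C(=O)OCC | intermediate
6 | ethyl (2E)-4-[(1S,5RS)-5-hydroxy-2,2-dimethyl-3-oxocyclohexyl]-2-methylbut-2-enoate | O=C1CC(O)C[C@H](C/C=C(\C)C(=O)OCC)C1(C)C | intermediate (not isolated)
7 | ethyl (2E)-4-[(1R)-2,2-dimethyl-3-oxocyclohex-4-en-1-yl]-2-methylbut-2-enoate | O=C1C=CC[C@H](C/C=C(\C)C(=O)OCC)C1(C)C | intermediate
8 | lithium (5R)-5-[(2E)-4-ethoxy-3-methyl-4-oxobut-2-en-1-yl]-6,6-dimethylcyclohex-1-en-1-olate | [Li+].[O-]C1=CCC[C@H](C/C=C(\C)C(=O)OCC)C1(C)C | intermediate (not isolated)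
9 | ethyl (2E)-2-methyl-4-[(1R,4RS)-2,2,4-trimethyl-3-oxocyclohexyl]but-2-enoate (epimers at the methyl-bearing carbon) | CC1CC[C@H](C/C=C(\C)C(=O)OCC)C(C)(C)C1=O | intermediate
10 | ethyl (2E)-2-methyl-4-[(1R)-2,2,4-trimethyl-3-{[(trifluoromethyl)sulfonyl]oxy}cyclohex-3-en-1-yl]but-2-enoate | CC1=C(OS(=O)(=O)C(F)(F)F)C(C)(C)[C@@H](C/C=C(\C)C(=O)OCC)CC1 | intermediate
11 | (2E)-3-methylpent-2-en-4-yn-1-ol | C#C/C(C)=C/CO | starting material
12 | (2E,4E)-3-methyl-5-(tributylstannyl)penta-2,4-dien-1-ol | CCCC[Sn](CCCC)(CCCC)/C=C/C(C)=C/CO | intermediate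
13 | ethyl (2E)-4-{(1R)-3-[(1E,3E)-5-hydroxy-3-methylpenta-1,3-dien-1-yl]-2,2,4-trimethylcyclohex-3-en-1-yl}-2-methylbut-2-enoate | CC1=C(/C=C/C(C)=C/CO)C(C)(C)[C@@H](C/C=C(\C)C(=O)OCC)CC1 | intermediate
14 | [(2E,4E)-5-{(5R)-5-[(2E)-4-ethoxy-3-methyl-4-oxobut-2-en-1-yl]-2,6,6-trimethylcyclohex-1-en-1-yl}-3-methylpenta-2,4-dien-1-yl]triphenylphosphonium bromide | CC1=C(/C=C/C(C)=C/C[P+](c2ccccc2)(c2ccccc2)c2ccccc2)C(C)(C)[C@@H](C/C=C(\C)C(=O)OCC)CC1.[Br-] | intermediate
15 | (2E,4E,6E)-2,7-dimethylocta-2,4,6-trienedial | O=C/C(C)=C/C=C/C=C(C)/C=O | starting material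
16 | ethyl (2E)-2-methyl-4-{(1R)-2,2,4-trimethyl-3-[(1E,3E)-3-methyl-5-(triphenyl-λ5-phosphanylidene)penta-1,3-dien-1-yl]cyclohex-3-en-1-yl}but-2-enoate | CC1=C(/C=C/C(C)=C/C=P(c2ccccc2)(c2ccccc2)c2ccccc2)C(C)(C)[C@@H](C/C=C(\C)C(=O)OCC)CC1 | intermediate (not isolated)
17 | ethyl (2E)-2-methyl-4-{(1R)-2,2,4-trimethyl-3-[(1E,3E,5E,7E,9E,11E)-3,7,12-trimethyl-13-oxotrideca-1,3,5,7,9,11-hexaen-1-yl]cyclohex-3-en-1-yl}but-2-enoate (C11=C12 drawn E) | CC1=C(/C=C/C(C)=C/C=C/C(C)=C/C=C/C=C(C)/C=O)C(C)(C)[C@@H](C/C=C(\C)C(=O)OCC)CC1 | intermediate (not isolated)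
18 | (2R,2'R)-2,2'-bis[(2E)-4-ethoxy-3-methyl-4-oxobut-2-en-1-yl]-β,β-carotene | CC1=C(/C=C/C(C)=C/C=C/C(C)=C/C=C/C=C(C)/C=C/C=C(C)/C=C/C2=C(C)CC[C@H](C/C=C(\C)C(=O)OCC)C2(C)C)C(C)(C)[C@@H](C/C=C(\C)C(=O)OCC)CC1 | intermediate
19 | (2R,2'R)-2,2'-bis[(2E)-4-hydroxy-3-methylbut-2-en-1-yl]-β,β-carotene | CC1=C(/C=C/C(C)=C/C=C/C(C)=C/C=C/C=C(C)/C=C/C=C(C)/C=C/C2=C(C)CC[C@H](C/C=C(\C)CO)C2(C)C)C(C)(C)[C@@H](C/C=C(\C)CO)CC1 | target

**Step count.** Total: 10 steps. Longest linear sequence: 9 steps (steps 1–5 and 7–10, from 1 to 19); step 6 is a one-step side branch.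

**Steps most likely to fail**

1. Step 3 (key step). Intermolecular self-condensation of the aldehyde, or sluggish enamine formation at the hindered tert-alkyl methyl ketone, could outrun the ring closure. Fallback, setting out from 5: the aldehyde alone would be converted into its dimethyl acetal (CH(OMe)3, pyridinium p-toluenesulfonate, MeOH; the hindered ketone should not ketalise) to give ethyl (2E,5S)-5-(2,2-dimethoxyethyl)-2,6,6-trimethyl-7-oxooct-2-enoate F1. Treatment with TMSOTf/i-Pr2NEt in CH2Cl2 would form in the flask the silyl enol ether ethyl (2E,5S)-5-(2,2-dimethoxyethyl)-2,6,6-trimethyl-7-[(trimethylsilyl)oxy]octa-2,7-dienoate F2 and promote its Mukaiyama-type addition to the oxocarbenium ion derived from the acetal. This closes the same C4–C5 bond and gives the β-methoxy ketone ethyl (2E)-4-[(1S,5RS)-5-methoxy-2,2-dimethyl-3-oxocyclohexyl]-2-methylbut-2-enoate F3, from which DBU would eliminate methanol to rejoin the route at 7.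

2. Step 4. Proton exchange between product and enolate could lead to over-methylation, 1,2-reduction could compete, and the enolate could add intramolecularly to the enoate arm. Fallback, setting out from 7: 1,4-hydrosilylation with Et3SiH and catalytic RhCl(PPh3)3 would give the isolable silyl enol ether ethyl (2E)-4-{(1R)-2,2-dimethyl-3-[(triethylsilyl)oxy]cyclohex-3-en-1-yl}-2-methylbut-2-enoate F4. Fluoride (benzyltrimethylammonium fluoride, MeI, THF, 4 Å MS) would then release a boron-free enolate for regiospecific C-methylation, rejoining the route at 9.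

3. Step 7. Oxidative addition and transmetalation at the tetrasubstituted triflate, flanked by C(CH3)2 and the C5 methyl group, may be slow, so that protodestannylation or stannane homocoupling takes over. Fallback, setting out from 10: a Heck reaction with but-3-en-2-one (Pd(OAc)2, PPh3, Et3N, DMF, 70 °C) would give the dienone ethyl (2E)-2-methyl-4-{(1R)-2,2,4-trimethyl-3-[(1E)-3-oxobut-1-en-1-yl]cyclohex-3-en-1-yl}but-2-enoate F5. Addition of CH2=CHMgBr (LaCl3·2LiCl, THF, −78 °C; the ketone should react ahead of the conjugated ester) would give the tertiary carbinol ethyl (2E)-4-{(1R)-3-[(1E)-3-hydroxy-3-methylpenta-1,4-dien-1-yl]-2,2,4-trimethylcyclohex-3-en-1-yl}-2-methylbut-2-enoate F6. Ph3P·HBr in EtOH would convert F6 with allylic transposition into the same phosphonium salt, rejoining the route at 14.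

**Further compounds**
F1 | step 3 | ethyl (2E,5S)-5-(2,2-dimethoxyethyl)-2,6,6-trimethyl-7-oxooct-2-enoate | CC(=O)C(C)(C)[C@H](CC(OC)OC)C/C=C(\C)C(=O)OCC
F2 | step 3 | ethyl (2E,5S)-5-(2,2-dimethoxyethyl)-2,6,6-trimethyl-7-[(trimethylsilyl)oxy]octa-2,7-dienoate | C=C(O[Si](C)(C)C)C(C)(C)[C@H](CC(OC)OC)C/C=C(\C)C(=O)OCC
F3 | step 3 | ethyl (2E)-4-[(1S,5RS)-5-methoxy-2,2-dimethyl-3-oxocyclohexyl]-2-methylbut-2-enoate | O=C1CC(OC)C[C@H](C/C=C(\C)C(=O)OCC)C1(C)C
F4 | step 4 | ethyl (2E)-4-{(1R)-2,2-dimethyl-3-[(triethylsilyl)oxy]cyclohex-3-en-1-yl}-2-methylbut-2-enoate | CC[Si](CC)(CC)OC1=CCC[C@H](C/C=C(\C)C(=O)OCC)C1(C)C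
F5 | step 7 | ethyl (2E)-2-methyl-4-{(1R)-2,2,4-trimethyl-3-[(1E)-3-oxobut-1-en-1-yl]cyclohex-3-en-1-yl}but-2-enoate | CC1=C(/C=C/C(C)=O)C(C)(C)[C@@H](C/C=C(\C)C(=O)OCC)CC1
F6 | step 7 | ethyl (2E)-4-{(1R)-3-[(1E)-3-hydroxy-3-methylpenta-1,4-dien-1-yl]-2,2,4-trimethylcyclohex-3-en-1-yl}-2-methylbut-2-enoate | CC1=C(/C=C/C(C)(O)C=C)C(C)(C)[C@@H](C/C=C(\C)C(=O)OCC)CC1
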